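Ring B (C5–C10, labdane numbering) is not built as a cyclohexane. It is grown from the cyclopentanone of an (R)-hydrindenedione by a Lewis-acid-promoted diazoacetate insertion that moves C7 from the ketone carbon C9 onto an incoming carbon, C8, which arrives with C17 attached as an ester. The step exploits two features of ring B: C9 lies between quaternary C10 and a methylene, so only C7 migrates, and C8 carries the one-carbon branch C17. One operation gives ring B with all its carbons and a C9-oxo/C8-ester pair; cross-coupling at C9 and reductive allylic transposition then set H-9 and the 8(17)-methylene. Ring A is finished by reductive hydroxymethylation, α-oxygenation and late angeloylation.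

Key step: step 3

Remark: labdane numbering is used for the decalin compounds (ring A: C1–C5 and C10; ring B: C5–C10; C17 = exocyclic methylene carbon; C18 = CH2OH carbon on C4; C19, C20 = methyls on C4, C10); in hydrindane 4 the ketone carbon next to the quaternary centre is the future C9; β-keto ester 6 is drawn as its keto tautomer.

Step 1
Reactants: 1 2-methylcyclopentane-1,3-dione; 2 pent-1-en-3-one
Product: 3 2-methyl-2-(3-oxopentyl)cyclopentane-1,3-dione
Conditions: H2O, AcOH (cat.), 75 °C
Reagents that add atoms: none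
Why: Michael addition of the acidic 1,3-dione to the enone under nearly neutral conditions should give the prochiral triketone without retro-Claisen cleavage.

Step 2
Reactants: 3 2-methyl-2-(3-oxopentyl)cyclopentane-1,3-dione
Product: 4 (7aR)-4,7a-dimethyl-2,3,7,7a-tetrahydro-1H-indene-1,5(6H)-dione
Conditions: D-phenylalanine (1 equiv), HClO4 (aq, 0.5 equiv), MeCN, 80 °C
Reagents that add atoms: none
Why: Hajos–Parrish–Eder–Sauer–Wiechert reaction, in which the enamine of the side-chain ketone with the D-amino acid should attack one of the two enantiotopic ring carbonyls and dehydrate to the (R)-enedione (mirror image of the L-amino acid series), setting quaternary C10.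

Step 3
Reactants: 4 (7aR)-4,7a-dimethyl-2,3,7,7a-tetrahydro-1H-indene-1,5(6H)-dione; 5 ethyl diazoacetate
Product: 6 ethyl (8aR)-5,8a-dimethyl-1,6-dioxo-1,2,3,4,6,7,8,8a-octahydronaphthalene-2-carboxylate
Conditions: BF3·OEt2, CH2Cl2, 0 °C → rt
Reagents that add atoms: none
Why: This is a Lewis-acid-promoted diazoacetate homologation (Tiffeneau–Demjanov-type ring expansion, the reaction type used for D-homoannulation of 17-keto steroids, which share this cyclopentanone next to an angular-methyl carbon): BF3 activates the saturated C9 carbonyl, the diazo carbon adds to it, and loss of N2 from the β-oxido diazonium ion is accompanied by a 1,2-shift of C7 from C9 to the new carbon C8. No ring is closed by cyclization; the five-membered ring (C5, C6, C7, C9, C10) becomes six-membered ring B by insertion of C8, which arrives bearing C17 as its ester. The only new stereocenter, C8, is enolizable (the product should be largely the hydrogen-bonded enol) and is removed in step 4, so it needs no control, and C10 is untouched. The step needs regioselectivity (migration of the methylene C7, not quaternary C10) and chemoselectivity (saturated versus conjugated ketone): the first is secured because the ester-bearing diazonium carbon turns away from the fully substituted C10 and places the C9–C7 bond anti to N2 (the less substituted carbon migrates in this reaction type), the second because the vinylogously deactivated C3 carbonyl is much less electrophilic towards the weakly nucleophilic diazo ester.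

Step 4
Reactants: 6 ethyl (8aR)-5,8a-dimethyl-1,6-dioxo-1,2,3,4,6,7,8,8a-octahydronaphthalene-2-carboxylate
Product: 7 ethyl (8aR)-5,8a-dimethyl-6-oxo-1-(trifluoromethylsulfonyloxy)-3,4,6,7,8,8a-hexahydronaphthalene-2-carboxylate
Conditions: Tf2O, iPr2NEt, CH2Cl2, −78 °C
Reagents that add atoms: trifluoromethanesulfonic anhydride, O=S(=O)(OS(=O)(=O)C(F)(F)F)C(F)(F)F
Why: Enol triflate formation: the β-keto ester is by far the most acidic site and can enolize only towards C8 (C10 is quaternary), so a single C8=C9 enol triflate should form while the ring A enone is left alone at low temperature.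

Step 5
Reactants: 8 furan-3-carbaldehyde
Product: 9 3-ethenylfuran
Conditions: Ph3PCH3Br, KOtBu, Et2O, 0 °C → rt
Reagents that add atoms: methyltriphenylphosphonium bromide, C[P+](c1ccccc1)(c1ccccc1)c1ccccc1.[Br-]
Why: Wittig methylenation of the aromatic aldehyde; the volatile vinylfuran is carried on as a solution.

Step 6
Reactants: 9 3-ethenylfuran; 7 ethyl (8aR)-5,8a-dimethyl-6-oxo-1-(trifluoromethylsulfonyloxy)-3,4,6,7,8,8a-hexahydronaphthalene-2-carboxylate
Product: 11 ethyl (10R)-15,16-epoxy-3-oxo-18-norlabda-4,8,13(16),14-tetraen-17-oate, via alkylborane 10 (not isolated)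
Conditions: 9-BBN, THF, 0 °C → rt; then 7, PdCl2(dppf) (cat., dppf = 1,1'-bis(diphenylphosphino)ferrocene), AsPh3, K3PO4 (aq), DMF, 50 °C
Reagents that add atoms: none
Why: Anti-Markovnikov hydroboration of the vinyl group and B-alkyl Suzuki–Miyaura coupling form the C9–C11 bond; fast oxidative addition of the electron-poor β-triflyloxy enoate should offset the hindrance at C9 next to quaternary C10.

Step 7
Reactants: 11 ethyl (10R)-15,16-epoxy-3-oxo-18-norlabda-4,8,13(16),14-tetraen-17-oate
Product: 13 (10S)-15,16-epoxy-17-hydroxy-18-norlabda-4,8,13(16),14-tetraen-3-one, via lithium dienolate 12 (not isolated)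
Conditions: LiN(iPr)2 (1.05 equiv), THF, −78 °C; then iBu2AlH (3 equiv), −78 → −20 °C; potassium sodium tartrate (aq)
Reagents that add atoms: none
Why: Kinetic deprotonation at C2 masks the ring A ketone as its cross-conjugated lithium dienolate (enolate as in-situ protecting group towards hydride), so that iBu2AlH should reduce only the C17 ester to the allylic alcohol (1,2-reduction of an enoate) and aqueous work-up returns the conjugated enone.

Step 8
Reactants: 13 (10S)-15,16-epoxy-17-hydroxy-18-norlabda-4,8,13(16),14-tetraen-3-one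
Product: 16 (9R,10S)-15,16-epoxy-18-norlabda-4,8(17),13(16),14-tetraen-3-one, via sulfonylhydrazine 14 (not isolated), via allylic diazene 15 (not isolated)
Conditions: 2-nitrobenzenesulfonylhydrazide, PPh3, diethyl azodicarboxylate, N-methylmorpholine, −30 °C → rt
Reagents that add atoms: none
Why: Reductive 1,3-transposition of an allylic alcohol (Mitsunobu displacement by the sulfonyl hydrazide, loss of sulfinic acid, retro-ene extrusion of N2 from the allylic diazene) should move the alkene to the exocyclic C8=C17 position and deliver hydrogen to C9 on the face opposite the pseudoaxial C10 methyl, giving H-9 trans to that methyl.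

Step 9
Reactants: 16 (9R,10S)-15,16-epoxy-18-norlabda-4,8(17),13(16),14-tetraen-3-one
Product: 18 (4S,5S,9R,10S)-15,16-epoxy-18-hydroxylabda-8(17),13(16),14-trien-3-one, via lithium enolate 17 (not isolated)
Conditions: Li, NH3/THF, tBuOH (1 equiv), −78 °C; isoprene; NH3 removed; CH2O (gas), THF, −78 → −40 °C; NH4Cl (aq)
Reagents that add atoms: formaldehyde, C=O
Why: Birch-type reductive alkylation of a 4-methyl octalone: axial protonation at the β-carbon C5 should give the trans-decalin, and the regiodefined C3/C4 enolate should take up formaldehyde on the face opposite the axial C10 methyl, placing the new CH2OH equatorial (trans to that methyl) at quaternary C4.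

Step 10
Reactants: 18 (4S,5S,9R,10S)-15,16-epoxy-18-hydroxylabda-8(17),13(16),14-trien-3-one
Product: 19 (4S,5S,9R,10S)-3,18-bis(tert-butyldimethylsilyloxy)-15,16-epoxylabda-2,8(17),13(16),14-tetraene
Conditions: TBSOTf (3 equiv), Et3N, CH2Cl2, 0 °C → rt
Reagents that add atoms: tert-butyldimethylsilyl trifluoromethanesulfonate, CC(C)(C)[Si](C)(C)OS(=O)(=O)C(F)(F)F
Why: Soft enolization and silylation should protect the primary alcohol and convert the ketone, which can enolize only towards C2, into its silyl enol ether in one operation.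

Step 11
Reactants: 19 (4S,5S,9R,10S)-3,18-bis(tert-butyldimethylsilyloxy)-15,16-epoxylabda-2,8(17),13(16),14-tetraene
Product: 21 (2S,4S,5S,9R,10S)-2,18-bis(tert-butyldimethylsilyloxy)-15,16-epoxylabda-8(17),13(16),14-trien-3-one, via silyloxy epoxide 20 (not isolated)
Conditions: dimethyldioxirane (1.05 equiv), acetone/CH2Cl2, −78 → −40 °C; then camphor-10-sulfonic acid (cat.), CH2Cl2, 0 °C
Reagents that add atoms: dimethyldioxirane, CC1(C)OO1
Why: Rubottom oxidation: the electron-rich silyl enol ether should be epoxidized much faster than the 1,1-disubstituted alkene or the furan, on the face opposite the two axial methyls (on C10 and C4), and 1,4-silyl migration opens the silyloxy epoxide to the 2-silyloxy ketone with the C2 oxygen equatorial (trans to the C10 methyl).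

Step 12
Reactants: 21 (2S,4S,5S,9R,10S)-2,18-bis(tert-butyldimethylsilyloxy)-15,16-epoxylabda-8(17),13(16),14-trien-3-one
Product: 23 (2S,4S,5S,9R,10S)-2,18-bis(tert-butyldimethylsilyloxy)-16-hydroxy-3-oxolabda-8(17),13-dien-15,16-olide (C16 epimers), via furan endoperoxide 22 (not isolated)
Conditions: O2, hν (visible), 5,10,15,20-tetraphenylporphyrin (cat.), iPr2NEt, CH2Cl2, −78 °C
Reagents that add atoms: dioxygen, O=O
Why: [4+2] cycloaddition of singlet oxygen to the furan and base-induced fragmentation of the endoperoxide by removal of the less hindered C15 proton (Kornblum–DeLaMare-type) should give the 16-hydroxy-15,16-olide regioselectively, while the much slower-reacting 1,1-disubstituted alkene is left.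

Step 13
Reactants: 23 (2S,4S,5S,9R,10S)-2,18-bis(tert-butyldimethylsilyloxy)-16-hydroxy-3-oxolabda-8(17),13-dien-15,16-olide
Product: 24 (2S,3S,4S,5S,9R,10S)-2,18-bis(tert-butyldimethylsilyloxy)-3-hydroxylabda-8(17),13-dien-15,16-olide
Conditions: NaBH4, MeOH/THF, 0 °C; then HCl (aq, 1 M)
Reagents that add atoms: none
Why: Borohydride reduction should convert the ring-opened aldehyde form of the hydroxybutenolide into the butenolide after relactonization and, in the same operation, reduce the C3 ketone by axial hydride attack on the face opposite the axial C4 and C10 methyls, giving the equatorial C3 alcohol trans to the C2 silyloxy group.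

Step 14
Reactants: 25 angelic acid; 24 (2S,3S,4S,5S,9R,10S)-2,18-bis(tert-butyldimethylsilyloxy)-3-hydroxylabda-8(17),13-dien-15,16-olide
Product: 27 (2S,3S,4S,5S,9R,10S)-3-angeloyloxy-2,18-bis(tert-butyldimethylsilyloxy)labda-8(17),13-dien-15,16-olide, via mixed anhydride 26 (not isolated)
Conditions: 2,4,6-trichlorobenzoyl chloride, Et3N, toluene, rt; then 24, 80 °C
Reagents that add atoms: none
Why: Yamaguchi esterification through the mixed anhydride, run without a nucleophilic amine catalyst, is the established way to acylate hindered secondary alcohols with angelic acid without Z to E isomerization, and C3–OH is the only free hydroxyl.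

Step 15
Reactants: 27 (2S,3S,4S,5S,9R,10S)-3-angeloyloxy-2,18-bis(tert-butyldimethylsilyloxy)labda-8(17),13-dien-15,16-olide
Product: 28 (2S,3S,4S,5S,9R,10S)-2,18-dihydroxy-3-[(2Z)-2-methylbut-2-enoyloxy]labda-8(17),13-dien-15,16-olide
Conditions: HF·pyridine, pyridine/THF, 0 °C → rt
Reagents that add atoms: none
Why: Buffered fluoride desilylation should remove both silyl ethers under mildly acidic conditions that avoid acyl migration and isomerization of the angelate.

Compound list
1 | 2-methylcyclopentane-1,3-dione | CC1C(=O)CCC1=O | starting material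
2 | pent-1-en-3-one | C=CC(=O)CC | starting material
3 | 2-methyl-2-(3-oxopentyl)cyclopentane-1,3-dione | CCC(=O)CCC1(C)C(=O)CCC1=O | intermediate
4 | (7aR)-4,7a-dimethyl-2,3,7,7a-tetrahydro-1H-indene-1,5(6H)-dione | O=C1CCC2=C(C)C(=O)CC[C@@]12C | intermediate
5 | ethyl diazoacetate | CCOC(=O)C=[N+]=[N-] | starting material
6 | ethyl (8aR)-5,8a-dimethyl-1,6-dioxo-1,2,3,4,6,7,8,8a-octahydronaphthalene-2-carboxylate (C2 epimers, largely enolized; labdane C9 ketone, C8 ester) | CCOC(=O)C1CCC2=C(C)C(=O)CC[C@@]2(C)C1=O | intermediate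
7 | ethyl (8aR)-5,8a-dimethyl-6-oxo-1-(trifluoromethylsulfonyloxy)-3,4,6,7,8,8a-hexahydronaphthalene-2-carboxylate | CCOC(=O)C1=C(OS(=O)(=O)C(F)(F)F)[C@]2(C)CCC(=O)C(C)=C2CC1 | intermediate
8 | furan-3-carbaldehyde | O=Cc1ccoc1 | starting material
9 | 3-ethenylfuran | C=Cc1ccoc1 | intermediate
10 | 9-[2-(furan-3-yl)ethyl]-9-borabicyclo[3.3.1]nonane | C(Cc1ccoc1)B1C2CCCC1CCC2 | intermediate (not isolated)
11 | ethyl (10R)-15,16-epoxy-3-oxo-18-norlabda-4,8,13(16),14-tetraen-17-oate | CCOC(=O)C1=C(CCc2ccoc2)[C@]2(C)CCC(=O)C(C)=C2CC1 | intermediate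
12 | lithium dienolate of 11 (O–Li on C3, C2=C3 and C4=C5) | CCOC(=O)C1=C(CCc2ccoc2)[C@]2(C)CC=C(O[Li])C(C)=C2CC1 | intermediate (not isolated)
13 | (10S)-15,16-epoxy-17-hydroxy-18-norlabda-4,8,13(16),14-tetraen-3-one | OCC1=C(CCc2ccoc2)[C@]2(C)CCC(=O)C(C)=C2CC1 | intermediate
14 | N-(C17-allyl)-N-(2-nitrophenylsulfonyl)hydrazine derived from 13 | NN(CC1=C(CCc2ccoc2)[C@]2(C)CCC(=O)C(C)=C2CC1)S(=O)(=O)c1ccccc1[N+](=O)[O-] | intermediate (not isolated)
15 | C17 allylic diazene derived from 14 | N=NCC1=C(CCc2ccoc2)[C@]2(C)CCC(=O)C(C)=C2CC1 | intermediate (not isolated)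
16 | (9R,10S)-15,16-epoxy-18-norlabda-4,8(17),13(16),14-tetraen-3-one (H-9 trans to the C10 methyl) | C=C1CCC2=C(C)C(=O)CC[C@@]2(C)[C@@H]1CCc1ccoc1 | intermediate
17 | lithium C3/C4 enolate of the (5S,9R,10S) trans-decalin (H-5 trans to the C10 methyl) | C=C1CC[C@H]2[C@@](C)(CCC(O[Li])=C2C)[C@@H]1CCc1ccoc1 | intermediate (not isolated)
18 | (4S,5S,9R,10S)-15,16-epoxy-18-hydroxylabda-8(17),13(16),14-trien-3-one | C=C1CC[C@H]2[C@@](C)(CCC(=O)[C@]2(C)CO)[C@@H]1CCc1ccoc1 | intermediate
19 | (4S,5S,9R,10S)-3,18-bis(tert-butyldimethylsilyloxy)-15,16-epoxylabda-2,8(17),13(16),14-tetraene | C=C1CC[C@H]2[C@@](C)(CC=C(O[Si](C)(C)C(C)(C)C)[C@]2(C)CO[Si](C)(C)C(C)(C)C)[C@@H]1CCc1ccoc1 | intermediate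
20 | 2,3-epoxide of 19 (oxirane oxygen trans to the C10 methyl) | C=C1CC[C@H]2[C@@](C)(C[C@@H]3O[C@]3(O[Si](C)(C)C(C)(C)C)[C@]2(C)CO[Si](C)(C)C(C)(C)C)[C@@H]1CCc1ccoc1 | intermediate (not isolated)
21 | (2S,4S,5S,9R,10S)-2,18-bis(tert-butyldimethylsilyloxy)-15,16-epoxylabda-8(17),13(16),14-trien-3-one | C=C1CC[C@H]2[C@@](C)(C[C@H](O[Si](C)(C)C(C)(C)C)C(=O)[C@]2(C)CO[Si](C)(C)C(C)(C)C)[C@@H]1CCc1ccoc1 | intermediate
22 | furan 2,5-endoperoxide of 21 | C=C1CC[C@H]2[C@@](C)(C[C@H](O[Si](C)(C)C(C)(C)C)C(=O)[C@]2(C)CO[Si](C)(C)C(C)(C)C)[C@@H]1CCC1=CC2OOC1O2 | intermediate (not isolated)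
23 | (2S,4S,5S,9R,10S)-2,18-bis(tert-butyldimethylsilyloxy)-16-hydroxy-3-oxolabda-8(17),13-dien-15,16-olide (C16 epimers) | C=C1CC[C@H]2[C@@](C)(C[C@H](O[Si](C)(C)C(C)(C)C)C(=O)[C@]2(C)CO[Si](C)(C)C(C)(C)C)[C@@H]1CCC1=CC(=O)OC1O | intermediate
24 | (2S,3S,4S,5S,9R,10S)-2,18-bis(tert-butyldimethylsilyloxy)-3-hydroxylabda-8(17),13-dien-15,16-olide | C=C1CC[C@H]2[C@@](C)(C[C@H](O[Si](C)(C)C(C)(C)C)[C@@H](O)[C@]2(C)CO[Si](C)(C)C(C)(C)C)[C@@H]1CCC1=CC(=O)OC1 | intermediate
25 | angelic acid, (2Z)-2-methylbut-2-enoic acid | C/C=C(/C)C(=O)O | starting material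
26 | angelic 2,4,6-trichlorobenzoic anhydride | C/C=C(/C)C(=O)OC(=O)c1c(Cl)cc(Cl)cc1Cl | intermediate (not isolated)
27 | (2S,3S,4S,5S,9R,10S)-3-angeloyloxy-2,18-bis(tert-butyldimethylsilyloxy)labda-8(17),13-dien-15,16-olide | C=C1CC[C@H]2[C@@](C)(C[C@H](O[Si](C)(C)C(C)(C)C)[C@@H](OC(=O)/C(C)=C\C)[C@]2(C)CO[Si](C)(C)C(C)(C)C)[C@@H]1CCC1=CC(=O)OC1 | intermediate
28 | (2S,3S,4S,5S,9R,10S)-2,18-dihydroxy-3-[(2Z)-2-methylbut-2-enoyloxy]labda-8(17),13-dien-15,16-olide | C=C1CC[C@H]2[C@@](C)(C[C@H](O)[C@@H](OC(=O)/C(C)=C\C)[C@]2(C)CO)[C@@H]1CCC1=CC(=O)OC1 | target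

Total steps: 15. Longest linear sequence: 14 steps (steps 1–4 and 6–15; step 5 is the side branch).

Steps most likely to fail

Step 7. Incomplete masking of the ring A ketone by enolization would allow partial reduction of the enone, and competing γ-deprotonation of the dienoate would erode the chemoselective ester reduction. The fallback sets out from 11 and returns at 16. Both carbonyl groups of 11 are reduced with excess iBu2AlH (CH2Cl2, −78 °C) to the 3,17-diol F1. The reductive transposition of step 8 is then run with one equivalent of the sulfonyl hydrazide at −30 °C, where the primary allylic C17 alcohol should react before the secondary one, to give the 8(17)-en-3-ol F2. MnO2 (CH2Cl2, rt) oxidizes the remaining allylic alcohol to enone 16.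

Step 14. Acylation of the C3 hydroxyl may be slow, since it is flanked by quaternary C4 and the silyloxy-bearing C2, and the activated angeloyl unit may isomerize from Z to E on prolonged heating. The fallback sets out from 24 and returns at 27. Alcohol 24 is esterified with 2-[bis(2,2,2-trifluoroethoxy)phosphoryl]propanoic acid (N,N'-dicyclohexylcarbodiimide, 4-dimethylaminopyridine, CH2Cl2) to the phosphonate ester F3. A Still–Gennari olefination (KN(SiMe3)2, 18-crown-6, THF, −78 °C, acetaldehyde) then builds the Z-configured 2-methylbut-2-enoate on the alcohol and gives 27.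

Step 11. The electrophilic oxidant may lose chemoselectivity (oxidative opening of the furan, epoxidation of the 8(17)-alkene), or the enol ether may hydrolyze prematurely. The fallback sets out from 18 and returns at 21. Only the primary alcohol of 18 is silylated (TBSCl, imidazole, DMF) to the silyloxy ketone F4. Its potassium enolate (KN(SiMe3)2, THF, −78 °C) is hydroxylated with 2-(phenylsulfonyl)-3-phenyloxaziridine, a reagent that leaves furans and isolated alkenes alone, on the face opposite the axial methyls to give the 2-hydroxy ketone F5. Silylation (TBSOTf, 2,6-lutidine, CH2Cl2) gives 21.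

Further compounds
F1 | step 7 | (10S)-15,16-epoxy-18-norlabda-4,8,13(16),14-tetraene-3,17-diol (C3 epimers) | OCC1=C(CCc2ccoc2)[C@]2(C)CCC(O)C(C)=C2CC1
F2 | step 7 | (9R,10S)-15,16-epoxy-18-norlabda-4,8(17),13(16),14-tetraen-3-ol (C3 epimers) | C=C1CCC2=C(C)C(O)CC[C@@]2(C)[C@@H]1CCc1ccoc1
F3 | step 14 | 3-O-{2-[bis(2,2,2-trifluoroethoxy)phosphoryl]propanoyl} ester of 24 | C=C1CC[C@H]2[C@@](C)(C[C@H](O[Si](C)(C)C(C)(C)C)[C@@H](OC(=O)C(C)P(=O)(OCC(F)(F)F)OCC(F)(F)F)[C@]2(C)CO[Si](C)(C)C(C)(C)C)[C@@H]1CCC1=CC(=O)OC1
F4 | step 11 | (4S,5S,9R,10S)-18-(tert-butyldimethylsilyloxy)-15,16-epoxylabda-8(17),13(16),14-trien-3-one | C=C1CC[C@H]2[C@@](C)(CCC(=O)[C@]2(C)CO[Si](C)(C)C(C)(C)C)[C@@H]1CCc1ccoc1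
F5 | step 11 | (2S,4S,5S,9R,10S)-18-(tert-butyldimethylsilyloxy)-2-hydroxy-15,16-epoxylabda-8(17),13(16),14-trien-3-one | C=C1CC[C@H]2[C@@](C)(C[C@H](O)C(=O)[C@]2(C)CO[Si](C)(C)C(C)(C)C)[C@@H]1CCc1ccoc1
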